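## Retrosynthetic overview

1. Target ⇒ ring α-alkoxy ketone: the enone C=C is unveiled last, by samarium-mediated α-deoxygenation and β-elimination of a 3-keto-4,5-diol acetal (quinic acid numbering).
2. Key disconnection CH2–C(=O): a C7 spiro-epoxide plus a C18 linoleoyl donor, joined by a blue-light nickel/photoredox acylative opening of the oxirane at its CH2 terminus.
3. Spiro-epoxide ⇒ carboxyl group of quinic acid (CO2H → CO2Me → CH2OH → oxirane). The C1–O bond is never broken, so the target's single stereocentre is C1 of (−)-quinic acid, carried through with retention.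
4. Ring order: the only carbocycle is bought in (−)-quinic acid and no ring of the target is built. The two rings made on the way (dioxane acetal first, oxirane second) are both opened again.

Assumption: (−)-quinic acid and (9Z,12Z)-octadeca-9,12-dienoic (linoleic) anhydride are taken as catalogue compounds.

Ring positions of the intermediates are given in quinic acid numbering (C1 = carbinol carbon). "BDA" means the butane-2,3-diacetal, a (2S,3S)-2,3-dimethoxybutane-2,3-diyl bridge between O4 and O5.

## Route

Step 1
Reactants: 1 (−)-quinic acid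
Product: 3 BDA-protected methyl quinate, via methyl quinate 2 (not isolated)
Conditions: butane-2,3-dione, HC(OMe)3, MeOH, TsOH·H2O (cat.), reflux
Reagents that add atoms: butane-2,3-dione CC(=O)C(C)=O; methanol CO; trimethyl orthoformate COC(OC)OC
Why: Fischer esterification and thermodynamically controlled butane-2,3-diacetal formation run together; only the trans-diequatorial 4,5-diol gives the trans-fused dioxane with both OMe groups axial (anomeric effect), which leaves the 1-OH and the axial 3-OH free and sets the two acetal centres from the bought diol configuration.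

Step 2
Reactants: 3 BDA-protected methyl quinate
Product: 4 1-(hydroxymethyl) triol (CO2Me of 3 reduced to CH2OH)
Conditions: NaBH4, EtOH, 0 °C to rt
Reagents that add atoms: none
Why: Hydroxyl-assisted borohydride reduction of an α-hydroxy ester gives the primary alcohol and touches neither the acetal nor any stereocentre.

Step 3
Reactants: 4 1-(hydroxymethyl) triol
Product: 6 spiro-epoxide (oxirane O = former 1-OH oxygen; oxirane CH2 = former carboxyl carbon), via primary tosylate 5 (not isolated)
Conditions: TsCl, Et3N, Bu2SnO (cat.), CH2Cl2, 0 °C; then DBU, rt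
Reagents that add atoms: none
Why: Tin-acetal-directed monosulfonylation picks the primary hydroxyl of the 1,2-diol and the tertiary alkoxide then closes the oxirane by 3-exo-tet displacement (intramolecular Williamson etherification); the C1–O bond is never broken, so the carbinol configuration is retained, and the 3-OH, trans to the CH2OTs arm, cannot cyclise.

Step 4
Reactants: 6 spiro-epoxide; 7 linoleic anhydride
Product: 9 β-hydroxy ketone (C1 bears OH and CH2C(=O)-(8Z,11Z)-heptadeca-8,11-dienyl), via iodohydrin 8 (not isolated)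
Conditions: NiBr2(dme) (10 mol %), 4,4'-di-tert-butyl-2,2'-bipyridine (12 mol %), 2,4,5,6-tetra(carbazol-9-yl)isophthalonitrile (4CzIPN, 2 mol %), NaI (0.5 equiv), Et3N·HCl (0.2 equiv), Hantzsch ester (1.5 equiv), DMA, 450 nm LEDs, 25 °C
Reagents that add atoms: none
Why: Proposed new method: iodide (with Et3N·HCl as proton shuttle) opens the 2,2-disubstituted oxirane reversibly at CH2 to iodohydrin 8, photoexcited 4CzIPN is reduced by the Hantzsch ester and passes its electrons to nickel, zerovalent nickel inserts into the anhydride C(acyl)–O bond, monovalent nickel abstracts iodine from 8, and the β-hydroxy-neopentyl radical (no β-hydrogen, so no β-hydride loss) is captured by the acyl-nickel species, whose reductive elimination forges the CH2–C(=O) bond without touching the C–O bond of the carbinol stereocentre (retention); the closest known reaction types are the nickel/photoredox cross-electrophile coupling of epoxides with aryl halides through in-situ iodohydrins and the nickel-catalysed reductive acylation of alkyl iodides with anhydrides, but their merger into an epoxide-to-tertiary-aldol acylation has not been shown.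

Step 5
Reactants: 9 β-hydroxy ketone
Product: 10 ring 3-ketone (α-alkoxy ketone)
Conditions: Dess–Martin periodinane, pyridine, CH2Cl2, 0 °C to rt
Reagents that add atoms: none
Why: Dess–Martin oxidation converts the only secondary alcohol (tertiary alcohol, acetal and skipped Z,Z-diene are inert), and pyridine buffering prevents β-elimination of the tertiary 1-OH.

Step 6
Reactants: 10 ring 3-ketone
Product: 12 (5S)-5-hydroxy-5-[(10Z,13Z)-2-oxononadeca-10,13-dien-1-yl]cyclohex-2-en-1-one, via samarium enolate 11 (not isolated)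
Conditions: SmI2 (2.2 equiv), THF, −78 to 0 °C; pH 7 phosphate buffer
Reagents that add atoms: none
Why: Divalent samarium cleaves the α C4–O bond of the α-alkoxy ketone (two-electron α-deoxygenation) to the regiodefined samarium enolate 11, whose β-alkoxy group on C5 then leaves in an E1cB step (the samarium-enolate β-elimination known from α-halo-β-hydroxy carbonyl compounds), giving the C4=C5 enone and shedding the acetal, while the chain ketone (no α leaving group, no proton source) and the carbinol stereocentre stay untouched.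

## Compound list

1 | (−)-quinic acid, (1S,3R,4S,5R)-1,3,4,5-tetrahydroxycyclohexane-1-carboxylic acid (1-OH, 3-OH, 4-OH on one face; 5-OH and CO2H on the other) | O[C@@]1(C(=O)O)C[C@@H](O)[C@@H](O)[C@H](O)C1 | starting material
2 | methyl quinate (methyl ester of 1, formed in the flask in step 1) | COC(=O)[C@]1(O)C[C@@H](O)[C@@H](O)[C@H](O)C1 | intermediate
3 | methyl 4,5-O-[(2S,3S)-2,3-dimethoxybutane-2,3-diyl]quinate (trans-fused dioxane on O4/O5, both OMe axial; 1-OH and 3-OH free; ring centres as in 1) | COC(=O)[C@]1(O)C[C@@H](O)[C@H]2O[C@](C)(OC)[C@@](C)(OC)O[C@@H]2C1 | intermediate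
4 | triol: CO2Me of 3 reduced to CH2OH (1-OH and 3-OH free, 4,5-O-BDA, ring centres as in 1) | OC[C@]1(O)C[C@@H](O)[C@H]2O[C@](C)(OC)[C@@](C)(OC)O[C@@H]2C1 | intermediate
5 | primary p-toluenesulfonate of 4 (CH2OTs; formed in the flask in step 3) | Cc1ccc(cc1)S(=O)(=O)OC[C@]2(O)C[C@@H](O)[C@H]3O[C@](C)(OC)[C@@](C)(OC)O[C@@H]3C2 | intermediate
6 | spiro-epoxide: 1-oxaspiro[2.5]octane whose oxirane O is the former 1-OH oxygen (same face as the free 3-OH) and whose oxirane CH2 is the former carboxyl carbon; 4,5-O-BDA | C1O[C@]12C[C@@H](O)[C@H]3O[C@](C)(OC)[C@@](C)(OC)O[C@@H]3C2 | intermediate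
7 | linoleic anhydride, (9Z,12Z)-octadeca-9,12-dienoic anhydride | CCCCC/C=C\C/C=C\CCCCCCCC(=O)OC(=O)CCCCCCC/C=C\C/C=C\CCCCC | starting material
8 | iodohydrin: 1-(iodomethyl) analogue of 4 (formed in the flask in step 4) | IC[C@]1(O)C[C@@H](O)[C@H]2O[C@](C)(OC)[C@@](C)(OC)O[C@@H]2C1 | intermediate
9 | (10Z,13Z)-1-(1,3-dihydroxy-4,5-O-BDA-cyclohexyl)nonadeca-10,13-dien-2-one (chain on the face of the former CO2H; ring centres as in 1) | CCCCC/C=C\C/C=C\CCCCCCCC(=O)C[C@]1(O)C[C@@H](O)[C@H]2O[C@](C)(OC)[C@@](C)(OC)O[C@@H]2C1 | intermediate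
10 | 3-oxo analogue of 9 (ring ketone at quinic C3, tertiary 1-OH free, 4,5-O-BDA) | CCCCC/C=C\C/C=C\CCCCCCCC(=O)C[C@]1(O)CC(=O)[C@H]2O[C@](C)(OC)[C@@](C)(OC)O[C@@H]2C1 | intermediate
11 | samarium enolate: C3–O–SmI2 with C3=C4; O5 still carries the opened acetal chain ending in O–SmI2 (formed in the flask in step 6) | CCCCC/C=C\C/C=C\CCCCCCCC(=O)C[C@]1(O)CC(O[Sm](I)I)=C[C@H](O[C@](C)(OC)[C@@](C)(OC)O[Sm](I)I)C1 | intermediate
12 | (5S)-5-hydroxy-5-[(10Z,13Z)-2-oxononadeca-10,13-dien-1-yl]cyclohex-2-en-1-one | CCCCC/C=C\C/C=C\CCCCCCCC(=O)C[C@@]1(O)CC=CC(=O)C1 | target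

## Totals and risks

Total step count: 6. Longest linear sequence: 6 steps (1 to 12).

**Step 4 (proposed new reaction).** Risks are O-acylation of the free 3-OH by the anhydride, hydrodeiodination of the radical by the Hantzsch ester, hydrogen abstraction at the bis-allylic CH2, and Z/E scrambling. The 450 nm light is not absorbed by the skipped diene and the 4CzIPN triplet is too low in energy to sensitise isolated alkenes.

The fallback uses known Corey–Seebach dithiane umpolung; it sets out from 6 and comes back at 9. Commercial (9Z,12Z)-octadeca-9,12-dien-1-ol is oxidised with Dess–Martin periodinane to (9Z,12Z)-octadeca-9,12-dienal F1. Propane-1,3-dithiol and BF3·OEt2 convert it into 2-[(8Z,11Z)-heptadeca-8,11-dien-1-yl]-1,3-dithiane F2. n-BuLi (THF, −30 °C) gives the 2-lithio-dithiane F3; 2.2 equiv are used, the first taking the 3-OH proton. F3 opens epoxide 6 at CH2 to the dithiane carbinol F4. MeI, CaCO3 in aqueous MeCN then unmasks the ketone and gives 9.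

**Step 6 (samarium cascade).** Risks are protonation of the enolate before β-elimination, over-reduction of the enone, and dehydration of the product to a phenol.

The fallback removes the two oxygens as an alkene before oxidation; it sets out from 9 (step 5 is then not used) and comes back at 12. Ac2O/pyridine acetylates only the secondary 3-OH and gives the 3-O-acetate F5. TFA/H2O in CH2Cl2 at 0 °C removes the acetal and gives the trans-4,5-diol F6. Garegg–Samuelsson deoxygenation (PPh3, imidazole, 2,4,5-triiodoimidazole, toluene, 100 °C) gives the cyclohex-4-enyl acetate F7. K2CO3/MeOH at 0 °C gives the allylic alcohol F8, and MnO2 in CH2Cl2 oxidises it to 12.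

**Step 3 (chemoselective epoxide formation).** The risk is competing sulfonylation of the free 3-OH, or a 1,3-stannylene across the 1-OH and 3-OH.

The fallback blocks the competing hydroxyl first; it sets out from 3 and comes back at 6. Et3SiCl and imidazole in DMF silylate the secondary 3-OH of 3 and give the triethylsilyl ether F9. NaBH4 in EtOH gives the silylated diol F10. TsCl, Et3N and Bu2SnO give the silylated tosylate F11 (not isolated), and DBU closes it to the silylated spiro-epoxide F12. Bu4NF in THF at 0 °C returns 6.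

## Further compounds

F1 | step 4 | (9Z,12Z)-octadeca-9,12-dienal | CCCCC/C=C\C/C=C\CCCCCCCC=O
F2 | step 4 | 2-[(8Z,11Z)-heptadeca-8,11-dien-1-yl]-1,3-dithiane | CCCCC/C=C\C/C=C\CCCCCCCC1SCCCS1
F3 | step 4 | 2-lithio-2-[(8Z,11Z)-heptadeca-8,11-dien-1-yl]-1,3-dithiane | CCCCC/C=C\C/C=C\CCCCCCCC1([Li])SCCCS1
F4 | step 4 | dithiane carbinol: 9 with the chain C=O masked as its 1,3-dithiane | CCCCC/C=C\C/C=C\CCCCCCCC1(SCCCS1)C[C@]2(O)C[C@@H](O)[C@H]3O[C@](C)(OC)[C@@](C)(OC)O[C@@H]3C2
F5 | step 6 | 3-O-acetate of 9 | CCCCC/C=C\C/C=C\CCCCCCCC(=O)C[C@]1(O)C[C@@H](OC(C)=O)[C@H]2O[C@](C)(OC)[C@@](C)(OC)O[C@@H]2C1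
F6 | step 6 | 3-O-acetyl trans-4,5-diol (acetal removed from F5) | CCCCC/C=C\C/C=C\CCCCCCCC(=O)C[C@]1(O)C[C@@H](OC(C)=O)[C@@H](O)[C@H](O)C1
F7 | step 6 | cyclohex-4-enyl 3-acetate (C4=C5 alkene, tertiary 1-OH free) | CCCCC/C=C\C/C=C\CCCCCCCC(=O)C[C@]1(O)C[C@@H](OC(C)=O)C=CC1
F8 | step 6 | allylic alcohol (3-OH, C4=C5 alkene, tertiary 1-OH free) | CCCCC/C=C\C/C=C\CCCCCCCC(=O)C[C@]1(O)C[C@@H](O)C=CC1
F9 | step 3 | 3-O-triethylsilyl ether of 3 | COC(=O)[C@]1(O)C[C@@H](O[Si](CC)(CC)CC)[C@H]2O[C@](C)(OC)[C@@](C)(OC)O[C@@H]2C1
F10 | step 3 | 3-O-triethylsilyl ether of 4 | OC[C@]1(O)C[C@@H](O[Si](CC)(CC)CC)[C@H]2O[C@](C)(OC)[C@@](C)(OC)O[C@@H]2C1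
F11 | step 3 | 3-O-triethylsilyl ether of tosylate 5 | Cc1ccc(cc1)S(=O)(=O)OC[C@]2(O)C[C@@H](O[Si](CC)(CC)CC)[C@H]3O[C@](C)(OC)[C@@](C)(OC)O[C@@H]3C2
F12 | step 3 | 3-O-triethylsilyl ether of spiro-epoxide 6 | C1O[C@]12C[C@@H](O[Si](CC)(CC)CC)[C@H]3O[C@](C)(OC)[C@@](C)(OC)O[C@@H]3C2
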